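**Plan**

- Retrosynthetic cuts, in order: the ester C–O bond between the feruloyl group and the CH2O arm on C2; the O1–C8a aryl ether bond of the pyran; the C4–C4a bond (as an aryl–alkyne bond, the C3=C4 alkene coming from the alkyne); and the C3–C4 bond, back to the aldehyde of a 2-methylglycerol unit.
- Forward: (R)-2-methylglycidol is opened with 4-methoxybenzyl alcohol, oxidised and homologated to a tertiary propargylic alcohol. Sonogashira coupling with the iodinated, MOM-protected fluoroacetophenone and Z-selective semihydrogenation give the open chain. The pyran, the only ring made, is then closed at O1–C8a. PMB removal, esterification with O-MOM ferulic acid and acidic MOM cleavage finish the synthesis.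
- Enabling feature: C8a of the benzo ring lies para to the C6 acetyl carbonyl, so a fluoride on C8a is activated for addition–elimination, and the Z C3=C4 double bond holds the C2 tertiary alkoxide next to C8a.
- Stereochemistry: the single stereocentre C2 is the quaternary carbon of (R)-2-methylglycidol, and its C–O bond is never broken. The E enoate is taken from ferulic acid.

Key step: step 8

Remark: chromene numbering (O1, C2, C3, C4, C4a, C5–C8, C8a) is used throughout, and iodination of 4-fluoro-2-hydroxyacetophenone is assumed to go para to the hydroxyl, as is usual for 2-hydroxyacetophenones.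

**Route**

Step 1
Reactants: 1 (R)-2-methylglycidol; 2 4-methoxybenzyl alcohol
Product: 3 (R)-3-[(4-methoxybenzyl)oxy]-2-methylpropane-1,2-diol
Conditions: 2 (4 equiv), NaH (0.2 equiv), DMF, 60 °C, slow addition of 1
Reagents that add atoms: none
Why: Base-catalysed SN2 epoxide opening by the 4-methoxybenzyl alkoxide at the unsubstituted CH2 leaves the C–O bond at the quaternary carbon untouched, so the configuration of 1 passes into 3; a Payne rearrangement of the glycidoxide is degenerate and returns the same enantiomer, and the excess of 2 suppresses oligomerisation.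

Step 2
Reactants: 3 (R)-3-[(4-methoxybenzyl)oxy]-2-methylpropane-1,2-diol
Product: 4 (S)-2-hydroxy-3-[(4-methoxybenzyl)oxy]-2-methylpropanal
Conditions: IBX (2-iodoxybenzoic acid), DMSO, rt; used crude
Reagents that add atoms: none
Why: IBX oxidation takes the primary hydroxyl of a 1,2-diol to the aldehyde without glycol cleavage and cannot oxidise the tertiary hydroxyl; the stereocentre carries no hydrogen and cannot epimerise (the descriptor becomes S only because CHO outranks CH2OPMB).

Step 3
Reactants: 4 (S)-2-hydroxy-3-[(4-methoxybenzyl)oxy]-2-methylpropanal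
Product: 5 (R)-1-[(4-methoxybenzyl)oxy]-2-methylbut-3-yn-2-ol
Conditions: dimethyl (1-diazo-2-oxopropyl)phosphonate, K2CO3, MeOH, 0 °C → rt
Reagents that add atoms: dimethyl (1-diazo-2-oxopropyl)phosphonate, COP(=O)(OC)C(=[N+]=[N-])C(C)=O
Why: Seyferth–Gilbert homologation in the Ohira–Bestmann variant: methanolysis of the reagent gives the diazomethylphosphonate anion, which adds to the aldehyde, and elimination of phosphate, loss of N2 and a 1,2-hydride shift in the alkylidene carbene give the terminal alkyne, with free hydroxyls tolerated and the quaternary carbinol not involved.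

Step 4
Reactants: 6 4-fluoro-2-hydroxyacetophenone
Product: 7 1-(4-fluoro-2-hydroxy-5-iodophenyl)ethanone
Conditions: NIS, TFA (cat.), MeCN, rt
Reagents that add atoms: N-iodosuccinimide, O=C1CCC(=O)N1I
Why: Electrophilic aromatic iodination goes para to the hydroxyl, a carbon that is also ortho to fluorine and meta to the acetyl group, whereas the other activated position is flanked by OH and F.

Step 5
Reactants: 7 1-(4-fluoro-2-hydroxy-5-iodophenyl)ethanone
Product: 8 1-[4-fluoro-5-iodo-2-(methoxymethoxy)phenyl]ethanone
Conditions: NaH, MOMCl, DMF, 0 °C → rt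
Reagents that add atoms: chloromethyl methyl ether, COCCl
Why: O-alkylation of the sodium phenoxide with MOMCl masks the phenol, which as a phenoxide would deactivate the ring in step 8 and could cyclise onto the alkyne after step 6.

Step 6
Reactants: 8 1-[4-fluoro-5-iodo-2-(methoxymethoxy)phenyl]ethanone; 5 (R)-1-[(4-methoxybenzyl)oxy]-2-methylbut-3-yn-2-ol
Product: 9 (R)-1-[4-fluoro-5-{3-hydroxy-4-[(4-methoxybenzyl)oxy]-3-methylbut-1-yn-1-yl}-2-(methoxymethoxy)phenyl]ethanone
Conditions: PdCl2(PPh3)2 (cat.), CuI (cat.), Et3N, THF, rt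
Reagents that add atoms: none
Why: Sonogashira coupling: zerovalent palladium inserts only into the C–I bond (C–F is inert) and free tertiary propargylic alcohols are standard partners, which forms the future C4–C4a bond.

Step 7
Reactants: 9 (R)-1-[4-fluoro-5-{3-hydroxy-4-[(4-methoxybenzyl)oxy]-3-methylbut-1-yn-1-yl}-2-(methoxymethoxy)phenyl]ethanone
Product: 10 (R,Z)-1-[4-fluoro-5-{3-hydroxy-4-[(4-methoxybenzyl)oxy]-3-methylbut-1-en-1-yl}-2-(methoxymethoxy)phenyl]ethanone
Conditions: H2 (1 atm), Pd/CaCO3 poisoned with Pb(OAc)2, quinoline, EtOAc, rt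
Reagents that add atoms: none
Why: Lindlar semihydrogenation delivers both hydrogens syn on the poisoned palladium surface to give the Z-alkene, quinoline restrains over-reduction, and the aryl fluoride, ketone, PMB and MOM ethers are inert.

Step 8
Reactants: 10 (R,Z)-1-[4-fluoro-5-{3-hydroxy-4-[(4-methoxybenzyl)oxy]-3-methylbut-1-en-1-yl}-2-(methoxymethoxy)phenyl]ethanone
Product: 11 (R)-1-[2-{[(4-methoxybenzyl)oxy]methyl}-7-(methoxymethoxy)-2-methyl-2H-chromen-6-yl]ethanone
Conditions: KOtBu (1.1 equiv), DMF (0.02 M), 0 °C → rt; aq. NH4Cl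
Reagents that add atoms: none
Why: KOtBu turns every molecule into a monoanion that shuttles, through the tBuOH formed, between the inert acetyl enolate and the C2 tertiary alkoxide; only the alkoxide reacts on, so the closure drains this equilibrium while no neutral ketone remains as an aldol acceptor. The alkoxide adds to C8a to give a Meisenheimer complex whose charge is carried by the para C6 acetyl carbonyl, and loss of fluoride restores the arene; this is an addition–elimination SNAr, and the closest known reaction type is the intramolecular etherification of carbonyl-activated aryl fluorides by tertiary alkoxides. The pyran closes in a 6-exo-trig sense at the arene carbon (the attacked C8a=C8 π bond lies outside the new ring). No stereocentre is created, and C2 keeps its R configuration because the C2–O bond, taken intact from the glycidol, is never broken. The step needs O-arylation by a hindered alkoxide in preference to enolate chemistry and intermolecular substitution, which the Z C3=C4 alkene (alkoxide held over C8a), the para-acyl activation and high dilution should secure. The positions of fluorine and of the alkenyl chain on the arene fix the linear 6-acetyl-7-oxy chromene.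

Step 9
Reactants: 11 (R)-1-[2-{[(4-methoxybenzyl)oxy]methyl}-7-(methoxymethoxy)-2-methyl-2H-chromen-6-yl]ethanone
Product: 12 (R)-1-[2-(hydroxymethyl)-7-(methoxymethoxy)-2-methyl-2H-chromen-6-yl]ethanone
Conditions: DDQ, CH2Cl2/pH 7 phosphate buffer, 0 °C
Reagents that add atoms: none
Why: Oxidative PMB cleavage: DDQ takes hydride from the electron-rich 4-methoxybenzylic position and water hydrolyses the oxocarbenium ion, while the chromene has no C–H at C2 and its acetyl-bearing arene is too electron-poor to be oxidised.

Step 10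
Reactants: 13 ferulic acid
Product: 15 (E)-3-[3-methoxy-4-(methoxymethoxy)phenyl]prop-2-enoic acid, via bis-MOM ferulate 14 (not isolated)
Conditions: NaH (2.2 equiv), MOMCl, DMF, 0 °C → rt; crude 14, LiOH, THF/H2O, rt; 1 M HCl to pH 4, 0 °C
Reagents that add atoms: chloromethyl methyl ether, COCCl; lithium hydroxide, [Li+].[OH-] (one carboxyl oxygen, by acyl–oxygen cleavage)
Why: Double O-alkylation of the disodium salt followed by saponification: the methoxymethyl ester is cleaved readily by hydroxide, whereas the aryl MOM ether is stable to base and the E alkene is untouched.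

Step 11
Reactants: 12 (R)-1-[2-(hydroxymethyl)-7-(methoxymethoxy)-2-methyl-2H-chromen-6-yl]ethanone; 15 (E)-3-[3-methoxy-4-(methoxymethoxy)phenyl]prop-2-enoic acid
Product: 16 [(R)-6-acetyl-7-(methoxymethoxy)-2-methyl-2H-chromen-2-yl]methyl (E)-3-[3-methoxy-4-(methoxymethoxy)phenyl]prop-2-enoate
Conditions: DCC, DMAP (cat.), CH2Cl2, 0 °C → rt
Reagents that add atoms: none
Why: Steglich esterification: DCC activates the acid as its O-acylisourea and DMAP relays the acyl group as an acylpyridinium ion to the primary alcohol, with no free phenol present to compete.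

Step 12
Reactants: 16 [(R)-6-acetyl-7-(methoxymethoxy)-2-methyl-2H-chromen-2-yl]methyl (E)-3-[3-methoxy-4-(methoxymethoxy)phenyl]prop-2-enoate
Product: 17 [(R)-6-acetyl-7-hydroxy-2-methyl-2H-chromen-2-yl]methyl (E)-3-(4-hydroxy-3-methoxyphenyl)prop-2-enoate (CNP0375196.1)
Conditions: 3 M aq. HCl, THF, 40 °C
Reagents that add atoms: none
Why: Acid-catalysed acetal hydrolysis removes both aryl MOM ethers (the C7 one assisted by the neighbouring acetyl carbonyl), while the hindered enoate ester and the acetyl-deactivated chromene should tolerate dilute acid at this temperature.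

**Compound list**

1 | (R)-2-methylglycidol | C[C@@]1(CO)CO1 | starting material
2 | 4-methoxybenzyl alcohol | COc1ccc(CO)cc1 | starting material
3 | (R)-3-[(4-methoxybenzyl)oxy]-2-methylpropane-1,2-diol | C[C@@](O)(CO)COCc1ccc(OC)cc1 | intermediate
4 | (S)-2-hydroxy-3-[(4-methoxybenzyl)oxy]-2-methylpropanal | C[C@@](O)(C=O)COCc1ccc(OC)cc1 | intermediate
5 | (R)-1-[(4-methoxybenzyl)oxy]-2-methylbut-3-yn-2-ol | C[C@@](O)(C#C)COCc1ccc(OC)cc1 | intermediate
6 | 4-fluoro-2-hydroxyacetophenone | CC(=O)c1ccc(F)cc1O | starting material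
7 | 1-(4-fluoro-2-hydroxy-5-iodophenyl)ethanone | CC(=O)c1cc(I)c(F)cc1O | intermediate
8 | 1-[4-fluoro-5-iodo-2-(methoxymethoxy)phenyl]ethanone | CC(=O)c1cc(I)c(F)cc1OCOC | intermediate
9 | (R)-1-[4-fluoro-5-{3-hydroxy-4-[(4-methoxybenzyl)oxy]-3-methylbut-1-yn-1-yl}-2-(methoxymethoxy)phenyl]ethanone | CC(=O)c1cc(C#C[C@@](C)(O)COCc2ccc(OC)cc2)c(F)cc1OCOC | intermediate
10 | (R,Z)-1-[4-fluoro-5-{3-hydroxy-4-[(4-methoxybenzyl)oxy]-3-methylbut-1-en-1-yl}-2-(methoxymethoxy)phenyl]ethanone | CC(=O)c1cc(/C=C\[C@@](C)(O)COCc2ccc(OC)cc2)c(F)cc1OCOC | intermediate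
11 | (R)-1-[2-{[(4-methoxybenzyl)oxy]methyl}-7-(methoxymethoxy)-2-methyl-2H-chromen-6-yl]ethanone | COc1ccc(COC[C@@]2(C)C=Cc3cc(C(C)=O)c(OCOC)cc3O2)cc1 | intermediate
12 | (R)-1-[2-(hydroxymethyl)-7-(methoxymethoxy)-2-methyl-2H-chromen-6-yl]ethanone | OC[C@@]1(C)C=Cc2cc(C(C)=O)c(OCOC)cc2O1 | intermediate
13 | ferulic acid | COc1cc(/C=C/C(=O)O)ccc1O | starting material
14 | methoxymethyl (E)-3-[3-methoxy-4-(methoxymethoxy)phenyl]prop-2-enoate (bis-MOM ferulate) | COCOC(=O)/C=C/c1ccc(OCOC)c(OC)c1 | intermediate
15 | (E)-3-[3-methoxy-4-(methoxymethoxy)phenyl]prop-2-enoic acid | COCOc1ccc(/C=C/C(=O)O)cc1OC | intermediate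
16 | [(R)-6-acetyl-7-(methoxymethoxy)-2-methyl-2H-chromen-2-yl]methyl (E)-3-[3-methoxy-4-(methoxymethoxy)phenyl]prop-2-enoate | COc1cc(/C=C/C(=O)OC[C@@]2(C)C=Cc3cc(C(C)=O)c(OCOC)cc3O2)ccc1OCOC | intermediate
17 | [(R)-6-acetyl-7-hydroxy-2-methyl-2H-chromen-2-yl]methyl (E)-3-(4-hydroxy-3-methoxyphenyl)prop-2-enoate (CNP0375196.1) | COc1cc(/C=C/C(=O)OC[C@@]2(C)C=Cc3cc(C(C)=O)c(O)cc3O2)ccc1O | target

**Summary**

Total step count: 12. Longest linear sequence: 9 steps (steps 1, 2, 3, 6, 7, 8, 9, 11, 12).

Steps most likely to fail: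

Step 8 (ring closure). Deprotonation of the acetyl methyl group may park the substrate as an enolate whose ring no longer accepts the alkoxide, or feed condensation, so that the closure stalls. The fallback changes the activating group to a nitrile, which cannot enolise and activates the para fluoride at least as strongly. It sets out from alkyne 5 and commercial 4-fluoro-2-hydroxybenzonitrile F1. Iodination with NIS would give 4-fluoro-2-hydroxy-5-iodobenzonitrile F2, and NaH/MOMCl would give 4-fluoro-5-iodo-2-(methoxymethoxy)benzonitrile F3. Sonogashira coupling of F3 with 5 would give (R)-4-fluoro-5-{3-hydroxy-4-[(4-methoxybenzyl)oxy]-3-methylbut-1-yn-1-yl}-2-(methoxymethoxy)benzonitrile F4. Semihydrogenation over Pd/CaCO3 poisoned with Pb(OAc)2 would give the (R,Z)-alkenyl benzonitrile F5, and KOtBu in DMF would close it to (R)-2-{[(4-methoxybenzyl)oxy]methyl}-7-(methoxymethoxy)-2-methyl-2H-chromene-6-carbonitrile F6. Addition of MeMgBr in THF would give the corresponding ethan-1-imine F7, and mild aqueous hydrolysis (aq. NH4Cl, silica) would give ketone 11, where the route is rejoined.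

Step 3 (homologation). Base-induced α-ketol rearrangement or self-condensation of the unprotected α-hydroxy aldehyde may outrun the homologation. The fallback homologates before the epoxide is opened, so that no free α-hydroxy aldehyde is ever present. It sets out from 1. Oxidation with TEMPO/PhI(OAc)2 in CH2Cl2 would give (S)-2-methyloxirane-2-carbaldehyde F8, kept in solution because it is volatile. Ohira–Bestmann homologation would give (R)-2-ethynyl-2-methyloxirane F9. Opening of F9 at its CH2 terminus with the sodium alkoxide of 2 (NaH, DMF) returns to the route at alkyne 5.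

Step 12 (MOM cleavage). Acid may ionise the allylic C2–O1 bond (ring opening with loss of configuration), hydrolyse the ester, or let the liberated formaldehyde alkylate the phenolic rings. The fallback places the only acid-requiring deprotection before the esterification and carries the ferulate phenol as an acetate. It sets out from 12 and 13. PPTS in warm tert-butanol would remove the carbonyl-assisted C7 MOM group to give (R)-1-[7-hydroxy-2-(hydroxymethyl)-2-methyl-2H-chromen-6-yl]ethanone F10. Ferulic acid 13 with Ac2O/pyridine would give (E)-3-(4-acetoxy-3-methoxyphenyl)prop-2-enoic acid F11. DCC/DMAP coupling of F10 and F11 at the primary hydroxyl would give [(R)-6-acetyl-7-hydroxy-2-methyl-2H-chromen-2-yl]methyl (E)-3-(4-acetoxy-3-methoxyphenyl)prop-2-enoate F12; the C7 phenol, hydrogen-bonded to the acetyl carbonyl, is the poorer nucleophile. NH4OAc in aqueous methanol would then cleave only the aryl acetate, returning to the route at target 17.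

**Further compounds**

F1 | step 8 | 4-fluoro-2-hydroxybenzonitrile | N#Cc1ccc(F)cc1O
F2 | step 8 | 4-fluoro-2-hydroxy-5-iodobenzonitrile | N#Cc1cc(I)c(F)cc1O
F3 | step 8 | 4-fluoro-5-iodo-2-(methoxymethoxy)benzonitrile | COCOc1cc(F)c(I)cc1C#N
F4 | step 8 | (R)-4-fluoro-5-{3-hydroxy-4-[(4-methoxybenzyl)oxy]-3-methylbut-1-yn-1-yl}-2-(methoxymethoxy)benzonitrile | COCOc1cc(F)c(C#C[C@@](C)(O)COCc2ccc(OC)cc2)cc1C#N
F5 | step 8 | (R,Z)-4-fluoro-5-{3-hydroxy-4-[(4-methoxybenzyl)oxy]-3-methylbut-1-en-1-yl}-2-(methoxymethoxy)benzonitrile | COCOc1cc(F)c(/C=C\[C@@](C)(O)COCc2ccc(OC)cc2)cc1C#N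
F6 | step 8 | (R)-2-{[(4-methoxybenzyl)oxy]methyl}-7-(methoxymethoxy)-2-methyl-2H-chromene-6-carbonitrile | COc1ccc(COC[C@@]2(C)C=Cc3cc(C#N)c(OCOC)cc3O2)cc1
F7 | step 8 | (R)-1-[2-{[(4-methoxybenzyl)oxy]methyl}-7-(methoxymethoxy)-2-methyl-2H-chromen-6-yl]ethan-1-imine | COc1ccc(COC[C@@]2(C)C=Cc3cc(C(C)=N)c(OCOC)cc3O2)cc1
F8 | step 3 | (S)-2-methyloxirane-2-carbaldehyde | C[C@@]1(C=O)CO1
F9 | step 3 | (R)-2-ethynyl-2-methyloxirane | C[C@@]1(C#C)CO1
F10 | step 12 | (R)-1-[7-hydroxy-2-(hydroxymethyl)-2-methyl-2H-chromen-6-yl]ethanone | OC[C@@]1(C)C=Cc2cc(C(C)=O)c(O)cc2O1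
F11 | step 12 | (E)-3-(4-acetoxy-3-methoxyphenyl)prop-2-enoic acid | CC(=O)Oc1ccc(/C=C/C(=O)O)cc1OC
F12 | step 12 | [(R)-6-acetyl-7-hydroxy-2-methyl-2H-chromen-2-yl]methyl (E)-3-(4-acetoxy-3-methoxyphenyl)prop-2-enoate | CC(=O)Oc1ccc(/C=C/C(=O)OC[C@@]2(C)C=Cc3cc(C(C)=O)c(O)cc3O2)cc1OC
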